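**Retrosynthetic overview**
1. Last disconnection: the bond between alkene carbon C5 of the pentenyl chain and C1 of the second 3,4-dimethoxyphenyl ring. It is made by a ligand-free Heck–Matsuda arylation of the fully functionalised, unprotected allyl compound with 3,4-dimethoxybenzenediazonium tetrafluoroborate. This one operation adds 10 of the 35 heavy atoms, sets the E-styrene and ends the synthesis with no protecting group left.
2. Enabling feature: the allyl CH=CH2 on C2 is the only monosubstituted C=C, because the butenoate C=C is trisubstituted and acceptor-bound. After insertion, Pd, C4, C3, C2, the carbinol C and the benzylic carbinol O can close a six-membered chelate, which leaves only the new benzylic C5–H available for syn β-hydride elimination.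
3. Ester C–O bond: primary-selective acylation of the syn-1,3-diol with O-TBS (Z)-2-(hydroxymethyl)but-2-enoic acid. The acid is made from crotonaldehyde via (Z)-2-iodobut-2-en-1-ol and Pd hydroxycarbonylation, so the geometry is stored in the alkenyl iodide.
4. C2–carbinol C bond and both stereocentres: Evans boron syn-aldol of (S)-4-benzyl-3-(pent-4-enoyl)oxazolidin-2-one with 3,4-dimethoxybenzaldehyde, then LiBH4.
5. Rings: no ring of the target is built, since both benzene rings are bought. The only temporary ring is the oxazolidinone auxiliary, which is removed in step 3.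

Key step: step 11

Remark: the SMILES is read as the syn diol monoester (carbinol C: S; C2: R) with a 4E styrene and a 2Z butenoate (CH3 cis to the ester carbonyl, angelate-type).

**Step 1**
Reactants: 1 (S)-4-benzyl-1,3-oxazolidin-2-one; 2 pent-4-enoyl chloride
Product: 4 (S)-4-benzyl-3-(pent-4-enoyl)-1,3-oxazolidin-2-one, via lithium oxazolidinide 3 (not isolated)
Conditions: n-BuLi, THF, −78 °C; then 2, −78 → 0 °C
Reagents that add atoms: none
Why: N-acylation of a lithiated oxazolidinone with an acid chloride is the standard entry to Evans imides and touches neither the auxiliary stereocentre nor the terminal alkene.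

**Step 2**
Reactants: 4 (S)-4-benzyl-3-(pent-4-enoyl)-1,3-oxazolidin-2-one; 5 3,4-dimethoxybenzaldehyde
Product: 8 (4S)-4-benzyl-3-{(2S)-2-[(S)-(3,4-dimethoxyphenyl)(hydroxy)methyl]pent-4-enoyl}-1,3-oxazolidin-2-one, via Z-dibutylboron enolate 6 (not isolated), via dibutylboron aldolate 7 (not isolated)
Conditions: n-Bu2BOTf, Et3N, CH2Cl2, 0 °C; 5, −78 → 0 °C; then pH 7 buffer, MeOH, 30% H2O2, 0 °C
Reagents that add atoms: none
Why: Evans boron syn-aldol reaction, in which soft enolisation gives the Z-enolate 6, this reacts through a closed Zimmerman–Traxler chair whose one enolate face is shielded by the benzyl group of the (S)-auxiliary so that both new stereocentres (2S, carbinol S, syn) are auxiliary-controlled, and the buffered peroxide work-up frees the alcohol from 7 without touching the isolated alkene.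

**Step 3**
Reactants: 8 syn-aldol adduct
Product: 9 (1S,2R)-1-(3,4-dimethoxyphenyl)-2-(prop-2-en-1-yl)propane-1,3-diol
Conditions: LiBH4, MeOH (1 equiv), THF, 0 °C
Reagents that add atoms: none
Why: Reductive cleavage of the imide with LiBH4 attacks the exocyclic carbonyl, releases the auxiliary and should give the 1,3-diol without epimerisation or retro-aldol, the change of the C2 descriptor from S to R being only a change in CIP ranking.

**Step 4**
Reactants: 10 (E)-but-2-enal (crotonaldehyde)
Product: 11 (Z)-2-iodobut-2-enal
Conditions: I2, K2CO3, DMAP (cat.), THF/H2O (1:1), rt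
Reagents that add atoms: iodine, II
Why: Baylis–Hillman-type α-iodination (conjugate addition of DMAP, iodination of the enolate, E1cB loss of DMAP) should give the favoured isomer with CH3 trans to CHO, which is the Z-iodide.

**Step 5**
Reactants: 11 (Z)-2-iodobut-2-enal
Product: 12 (Z)-2-iodobut-2-en-1-ol
Conditions: NaBH4, MeOH, 0 °C
Reagents that add atoms: none
Why: Borohydride 1,2-reduction of the enal leaves the C–I bond and the alkene geometry untouched.

**Step 6**
Reactants: 12 (Z)-2-iodobut-2-en-1-ol
Product: 13 tert-butyl{[(2Z)-2-iodobut-2-en-1-yl]oxy}dimethylsilane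
Conditions: TBSCl, imidazole, CH2Cl2, 0 °C → rt
Reagents that add atoms: tert-butyldimethylsilyl chloride, CC(C)(C)[Si](C)(C)Cl
Why: Standard silylation of a primary allylic alcohol masks the hydroxyl so that the acid made next cannot acylate itself.

**Step 7**
Reactants: 13 (Z)-alkenyl iodide TBS ether
Product: 14 (2Z)-2-{[(tert-butyldimethylsilyl)oxy]methyl}but-2-enoic acid
Conditions: Pd(OAc)2 (5 mol %), dppf (6 mol %), CO (1 atm), Et3N, DMF/H2O (5:1), 50 °C; citric acid work-up
Reagents that add atoms: carbon monoxide, [C-]#[O+]; water, O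
Why: Palladium-catalysed hydroxycarbonylation of an alkenyl iodide proceeds with retention through oxidative addition, CO insertion and hydrolysis of the acyl-palladium, so the carboxyl group takes the place of iodine cis to CH3 (Z).

**Step 8**
Reactants: 14 O-TBS (Z)-acid; 9 (1S,2R)-diol
Product: 16 (2R)-2-[(S)-(3,4-dimethoxyphenyl)(hydroxy)methyl]pent-4-en-1-yl (2Z)-2-{[(tert-butyldimethylsilyl)oxy]methyl}but-2-enoate, via mixed trichlorobenzoic anhydride 15 (not isolated)
Conditions: 2,4,6-Cl3C6H2COCl, Et3N, toluene, rt; then 9 (1.0 equiv), toluene, 70 °C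
Reagents that add atoms: none
Why: Yamaguchi-type mixed-anhydride esterification run without DMAP, the variant established for angelic-type acids because it avoids nucleophile-induced Z-to-E leakage, should acylate the unhindered primary hydroxyl well ahead of the secondary benzylic one when one equivalent of 15 is offered.

**Step 9**
Reactants: 16 TBS-protected ester
Product: 17 (2R)-2-[(S)-(3,4-dimethoxyphenyl)(hydroxy)methyl]pent-4-en-1-yl (2Z)-2-(hydroxymethyl)but-2-enoate
Conditions: HF·pyridine, pyridine, THF, 0 °C → rt
Reagents that add atoms: none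
Why: Fluoride-driven desilylation of a primary allylic TBS ether under pyridine-buffered conditions is mild enough for the ester, the Z-enoate and the acid-sensitive dimethoxybenzylic alcohol.

**Step 10**
Reactants: 18 3,4-dimethoxyaniline
Product: 19 3,4-dimethoxybenzenediazonium tetrafluoroborate
Conditions: NaNO2, 48% aq HBF4, H2O, 0 °C; filtration
Reagents that add atoms: sodium nitrite, [Na+].[O-]N=O; tetrafluoroboric acid, [H+].F[B-](F)(F)F
Why: Diazotisation of an electron-rich aniline in aqueous HBF4 precipitates the storable arenediazonium tetrafluoroborate.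

**Step 11**
Reactants: 17 unprotected allyl ester-diol; 19 3,4-dimethoxybenzenediazonium tetrafluoroborate
Product: 20 (2R,4E)-5-(3,4-dimethoxyphenyl)-2-[(S)-(3,4-dimethoxyphenyl)(hydroxy)methyl]pent-4-en-1-yl (2Z)-2-(hydroxymethyl)but-2-enoate (target)
Conditions: Pd2(dba)3 (3 mol %), 2,6-di-tert-butyl-4-methylpyridine (1.5 equiv), 19 (1.3 equiv), DMA, 23 °C
Reagents that add atoms: none
Why: Heck–Matsuda reaction, in which Pd(0) inserts into the C–N bond of 19 with loss of N2 to give a ligand-free cationic aryl-Pd(II), this binds the terminal alkene of 17 and adds syn with the aryl group going to the unsubstituted C5 and Pd to C4, and after C4–C5 rotation the new benzylic hydrogen is lost by syn β-hydride elimination while the hindered pyridine takes up HBF4 and returns Pd(0). The closest known reaction type is the room-temperature, ligand-free arylation of electronically unbiased terminal alkenes, free alkenols and homoallylic esters included, with arenediazonium salts, which is E-styrenyl selective. No ring is closed and no stereocentre is created; the E geometry follows from the β-hydride elimination transition state that keeps the aryl group and the C3 chain apart, and the two existing stereocentres are not enolisable under these conditions and are untouched as long as Pd does not walk past C3. Site selectivity among the C=C bonds rests on the substrate, since only the allyl CH=CH2 is monosubstituted, whereas the butenoate C=C is trisubstituted and acceptor-bound and the styrene formed is 1,2-disubstituted and conjugated. Positional selectivity (styrenyl rather than allyl-arene, no chain walking towards the carbinol) is secured by the carbinol oxygen, which can close the six-membered chelate Pd–C4–C3–C2–C(carbinol)–O in which the C3–H bonds cannot become syn-coplanar with Pd, and by the more hydridic benzylic C5–H next to the electron-rich ring. The buffered, oxidant-free conditions should leave both free hydroxyls, the ester and the Z-enoate alone, so the step gives the target directly and the acid-sensitive hydroxy-styrene pair never meets an earlier reagent.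

**Compound list**
1 | (S)-4-benzyl-1,3-oxazolidin-2-one | O=C1N[C@@H](Cc2ccccc2)CO1 | starting material
2 | pent-4-enoyl chloride | C=CCCC(=O)Cl | starting material
3 | lithium (S)-4-benzyl-2-oxo-1,3-oxazolidin-3-ide | [Li]N1[C@@H](Cc2ccccc2)COC1=O | intermediate
4 | (S)-4-benzyl-3-(pent-4-enoyl)-1,3-oxazolidin-2-one | C=CCCC(=O)N1[C@@H](Cc2ccccc2)COC1=O | intermediate
5 | 3,4-dimethoxybenzaldehyde | COc1ccc(C=O)cc1OC | starting material
6 | Z-dibutylboron enolate of 4 | C=CC/C=C(\OB(CCCC)CCCC)N1[C@@H](Cc2ccccc2)COC1=O | intermediate
7 | dibutylboron aldolate of 8 | O=C1OC[C@H](Cc2ccccc2)N1C(=O)[C@@H](CC=C)[C@H](OB(CCCC)CCCC)c1ccc(OC)c(OC)c1 | intermediate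
8 | (4S)-4-benzyl-3-{(2S)-2-[(S)-(3,4-dimethoxyphenyl)(hydroxy)methyl]pent-4-enoyl}-1,3-oxazolidin-2-one | O=C1OC[C@H](Cc2ccccc2)N1C(=O)[C@@H](CC=C)[C@H](O)c1ccc(OC)c(OC)c1 | intermediate
9 | (1S,2R)-1-(3,4-dimethoxyphenyl)-2-(prop-2-en-1-yl)propane-1,3-diol | OC[C@@H](CC=C)[C@H](O)c1ccc(OC)c(OC)c1 | intermediate
10 | (E)-but-2-enal | C/C=C/C=O | starting material
11 | (Z)-2-iodobut-2-enal | C/C=C(/C=O)I | intermediate
12 | (Z)-2-iodobut-2-en-1-ol | C/C=C(/CO)I | intermediate
13 | tert-butyl{[(2Z)-2-iodobut-2-en-1-yl]oxy}dimethylsilane | C/C=C(/CO[Si](C)(C)C(C)(C)C)I | intermediate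
14 | (2Z)-2-{[(tert-butyldimethylsilyl)oxy]methyl}but-2-enoic acid | C/C=C(/CO[Si](C)(C)C(C)(C)C)C(=O)O | intermediate
15 | mixed anhydride of 14 and 2,4,6-trichlorobenzoic acid | C/C=C(/CO[Si](C)(C)C(C)(C)C)C(=O)OC(=O)c1c(Cl)cc(Cl)cc1Cl | intermediate
16 | (2R)-2-[(S)-(3,4-dimethoxyphenyl)(hydroxy)methyl]pent-4-en-1-yl (2Z)-2-{[(tert-butyldimethylsilyl)oxy]methyl}but-2-enoate | C/C=C(/CO[Si](C)(C)C(C)(C)C)C(=O)OC[C@@H](CC=C)[C@H](O)c1ccc(OC)c(OC)c1 | intermediate
17 | (2R)-2-[(S)-(3,4-dimethoxyphenyl)(hydroxy)methyl]pent-4-en-1-yl (2Z)-2-(hydroxymethyl)but-2-enoate | C/C=C(/CO)C(=O)OC[C@@H](CC=C)[C@H](O)c1ccc(OC)c(OC)c1 | intermediate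
18 | 3,4-dimethoxyaniline | COc1ccc(N)cc1OC | starting material
19 | 3,4-dimethoxybenzenediazonium tetrafluoroborate | COc1ccc([N+]#N)cc1OC.F[B-](F)(F)F | intermediate
20 | (2R,4E)-5-(3,4-dimethoxyphenyl)-2-[(S)-(3,4-dimethoxyphenyl)(hydroxy)methyl]pent-4-en-1-yl (2Z)-2-(hydroxymethyl)but-2-enoate | C/C=C(/CO)C(=O)OC[C@@H](C/C=C/c1ccc(OC)c(OC)c1)[C@H](O)c1ccc(OC)c(OC)c1 | target

**Total step count:** 11
**Longest linear sequence:** 7 steps (steps 4, 5, 6, 7, 8, 9 and 11, from crotonaldehyde)

**Steps most likely to fail**

1. **Step 11.**
   - What may go wrong: positional leakage in the β-hydride elimination, followed by re-insertion of Pd–H (chain walking along C3–C2 towards the carbinol). The free carbinol oxygen may also capture the Pd-activated alkene (carboetherification), and the electron-rich diazonium salt may turn over slowly.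
   - Fallback: it sets out from 17. Cross-metathesis with vinylboronic acid pinacol ester (Hoveyda–Grubbs II catalyst, CH2Cl2, 40 °C) should convert the terminal alkene into the (E)-alkenylboronic acid pinacol ester F1. Suzuki–Miyaura coupling of F1 with commercial 4-iodo-1,2-dimethoxybenzene (Pd(dppf)Cl2, K3PO4, THF/H2O, rt) then forms the same aryl–alkenyl bond. The alkene position and geometry are already fixed at that point, and the sequence comes back to the route at 20.

2. **Step 8.**
   - What may go wrong: competing acylation of the secondary benzylic hydroxyl, erosion of the Z geometry while the carboxyl group is activated, or sluggish acyl transfer in the absence of a nucleophilic catalyst.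
   - Fallback: it sets out from 8. Silylation of the carbinol (TBSOTf, 2,6-lutidine, CH2Cl2, 0 °C) gives the O-TBS aldol adduct F2, and LiBH4 cleavage gives the mono-protected primary alcohol F3. A Mitsunobu esterification with 14 (PPh3, DIAD, THF, 0 °C), in which the alcohol and not the acid is activated, gives the bis-silyl ester F4. HF·pyridine/pyridine then removes both silyl groups and the sequence comes back to the route at 17.

3. **Step 7.**
   - What may go wrong: slow CO insertion at the α-branched alkenyl-palladium, β-silyloxy elimination from it, or partial loss of the silyl ether in the warm aqueous amine medium.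
   - Fallback: it sets out from 13. Iodine–lithium exchange (t-BuLi, 2.1 equiv, Et2O, −78 °C) gives the configurationally stable alkenyllithium F5. This is carboxylated at −78 °C with dry CO2 before any silyl migration can set in, and after mild acidic work-up the sequence comes back to the route at 14.

**Further compounds**
F1 | step 11 | (2R,4E)-2-[(S)-(3,4-dimethoxyphenyl)(hydroxy)methyl]-5-(4,4,5,5-tetramethyl-1,3,2-dioxaborolan-2-yl)pent-4-en-1-yl (2Z)-2-(hydroxymethyl)but-2-enoate | C/C=C(/CO)C(=O)OC[C@@H](C/C=C/B1OC(C)(C)C(C)(C)O1)[C@H](O)c1ccc(OC)c(OC)c1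
F2 | step 8 | (4S)-4-benzyl-3-{(2S)-2-[(S)-[(tert-butyldimethylsilyl)oxy](3,4-dimethoxyphenyl)methyl]pent-4-enoyl}-1,3-oxazolidin-2-one | O=C1OC[C@H](Cc2ccccc2)N1C(=O)[C@@H](CC=C)[C@H](O[Si](C)(C)C(C)(C)C)c1ccc(OC)c(OC)c1
F3 | step 8 | (2R)-2-{(S)-[(tert-butyldimethylsilyl)oxy](3,4-dimethoxyphenyl)methyl}pent-4-en-1-ol | OC[C@@H](CC=C)[C@H](O[Si](C)(C)C(C)(C)C)c1ccc(OC)c(OC)c1
F4 | step 8 | (2R)-2-{(S)-[(tert-butyldimethylsilyl)oxy](3,4-dimethoxyphenyl)methyl}pent-4-en-1-yl (2Z)-2-{[(tert-butyldimethylsilyl)oxy]methyl}but-2-enoate | C/C=C(/CO[Si](C)(C)C(C)(C)C)C(=O)OC[C@@H](CC=C)[C@H](O[Si](C)(C)C(C)(C)C)c1ccc(OC)c(OC)c1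
F5 | step 7 | (E)-1-[(tert-butyldimethylsilyl)oxy]but-2-en-2-yllithium (CH3 cis to Li) | C/C=C(/CO[Si](C)(C)C(C)(C)C)[Li]
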